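**Strategy.** The flavan is disconnected at C4–C4a and O1–C2. This leads back to a 3-(2,6-dibenzyloxy-4-hydroxyphenyl)flavone whose para oxygen carries a racemic 1-(4-benzyloxyphenyl)prop-2-ynyl group. Heating this ether triggers a propargyl Claisen shift, enolisation, a 1,5-hydrogen shift and an oxa-6π closure. One operation thus forges C4–C4a, re-forms O1–C2 and closes the pyran ring as a flav-3-ene. The step exploits ring D, the benzo ring of the flavan: O1 lies para to the flavone C3–flavan C6 bond, and the two carbons ortho to O1 (C4a and C8) are equivalent before the shift, so only the 6-linked flavan can form. C2 is set afterwards by iridium-catalysed asymmetric hydrogenation.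

Key step: step 9

Assumption: the target SMILES gives no descriptor for the axis between flavone C3 and flavan C6, so this axis is treated as not configurationally fixed and only C2 (S) is controlled.

Remark on the precursor: all six phenols are carried as benzyl ethers, so that neither the heat of step 9 nor the base of step 10 meets an acidic or acyl group and one hydrogenolysis ends the route. The two ring-D oxygens that flank the flavone must stay capped, so that only the propargylated oxygen can become O1.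

Remark on step 11: cod = cycloocta-1,5-diene; tBu-PHOX = 4-tert-butyl-2-[2-(diphenylphosphanyl)phenyl]-4,5-dihydro-1,3-oxazole; BArF = tetrakis[3,5-bis(trifluoromethyl)phenyl]borate. Which ligand antipode leads to (2S) would be fixed beforehand on 2-(4-benzyloxyphenyl)-4H-chromene.

**Step 1**
Reactants: 1 apigenin (5,7-dihydroxy-2-(4-hydroxyphenyl)-4H-chromen-4-one)
Product: 2 5,7-bis(benzyloxy)-2-[4-(benzyloxy)phenyl]-4H-chromen-4-one
Conditions: BnBr (4.5 equiv), K2CO3, nBu4NI (cat.), DMF, 80 °C
Reagents that add atoms: benzyl bromide, BrCc1ccccc1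
Why: Williamson ether synthesis on all three phenols; the hydrogen-bonded 5-OH reacts last, hence the excess of halide, the iodide catalyst and the heat.

**Step 2**
Reactants: 2 5,7-bis(benzyloxy)-2-[4-(benzyloxy)phenyl]-4H-chromen-4-one
Product: 4 5,7-bis(benzyloxy)-2-[4-(benzyloxy)phenyl]-3-iodo-4H-chromen-4-one, via 3-lithiochromenone 3 (not isolated)
Conditions: LiN(iPr)2 (1.2 equiv), THF, −78 °C; then I2, −78 °C to 0 °C
Reagents that add atoms: iodine, I-I
Why: C3 lithiation–iodination of a flavone, in which the lithium amide removes the vinylic C3–H alpha to the carbonyl and iodine traps the vinyllithium, so the halogen goes to C3 and not to C6 or C8 of the dialkoxy ring as electrophilic iodination could.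

**Step 3**
Reactants: 5 3,5-bis(benzyloxy)phenol
Product: 6 [3,5-bis(benzyloxy)phenoxy]triisopropylsilane
Conditions: iPr3SiCl, imidazole, DMF, rt
Reagents that add atoms: chlorotriisopropylsilane, CC(C)[Si](Cl)(C(C)C)C(C)C
Why: Silylation of a phenol; the bulky, non-coordinating silyl ether withstands n-BuLi, shields the two positions next to it and is later removed by fluoride without touching benzyl ethers.

**Step 4**
Reactants: 6 [3,5-bis(benzyloxy)phenoxy]triisopropylsilane
Product: 8 2-[2,6-bis(benzyloxy)-4-(triisopropylsilyloxy)phenyl]-4,4,5,5-tetramethyl-1,3,2-dioxaborolane, via 2,6-bis(benzyloxy)-4-(triisopropylsilyloxy)phenyllithium 7 (not isolated)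
Conditions: n-BuLi (1.1 equiv), THF, 0 °C; then iPrOBpin, −78 °C to rt
Reagents that add atoms: 2-isopropoxy-4,4,5,5-tetramethyl-1,3,2-dioxaborolane, CC(C)OB1OC(C)(C)C(C)(C)O1
Why: Directed ortho-metalation removes the one ring proton flanked by two benzyloxy groups (cooperative coordination, while the silyl ether neither directs nor leaves its neighbours accessible), and the aryllithium is trapped by the borate as the pinacol boronate.

**Step 5**
Reactants: 4 5,7-bis(benzyloxy)-2-[4-(benzyloxy)phenyl]-3-iodo-4H-chromen-4-one; 8 2-[2,6-bis(benzyloxy)-4-(triisopropylsilyloxy)phenyl]-4,4,5,5-tetramethyl-1,3,2-dioxaborolane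
Product: 9 5,7-bis(benzyloxy)-2-[4-(benzyloxy)phenyl]-3-[2,6-bis(benzyloxy)-4-(triisopropylsilyloxy)phenyl]-4H-chromen-4-one
Conditions: Pd(OAc)2 (5 mol %), SPhos (10 mol %), K3PO4, toluene/H2O (10:1), 100 °C
Reagents that add atoms: none
Why: Suzuki–Miyaura coupling of a 3-iodochromone with a 2,6-dialkoxyarylboronate; the bulky electron-rich biarylphosphine on zerovalent palladium is the ligand class that forms tetra-ortho-substituted biaryl bonds and should outpace protodeboronation.

**Step 6**
Reactants: 9 5,7-bis(benzyloxy)-2-[4-(benzyloxy)phenyl]-3-[2,6-bis(benzyloxy)-4-(triisopropylsilyloxy)phenyl]-4H-chromen-4-one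
Product: 10 5,7-bis(benzyloxy)-2-[4-(benzyloxy)phenyl]-3-[2,6-bis(benzyloxy)-4-hydroxyphenyl]-4H-chromen-4-one
Conditions: Bu4NF, THF, 0 °C
Reagents that add atoms: none
Why: Fluoride cleavage of the aryl silyl ether frees only the para phenol of ring D, since benzyl ethers and the chromone are inert to fluoride at 0 °C.

**Step 7**
Reactants: 11 4-(benzyloxy)benzaldehyde
Product: 13 racemic 1-[4-(benzyloxy)phenyl]prop-2-yn-1-yl methyl carbonate, via bromomagnesium 1-[4-(benzyloxy)phenyl]prop-2-yn-1-olate 12 (not isolated)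
Conditions: HC≡CMgBr, THF, 0 °C; then ClCO2Me, 0 °C to rt
Reagents that add atoms: ethynylmagnesium bromide, C#C[Mg]Br; methyl chloroformate, COC(=O)Cl
Why: Grignard 1,2-addition to the aldehyde gives the racemic alkoxide, which is acylated in the same flask so that the acid-sensitive, electron-rich carbinol is never isolated.

**Step 8**
Reactants: 10 5,7-bis(benzyloxy)-2-[4-(benzyloxy)phenyl]-3-[2,6-bis(benzyloxy)-4-hydroxyphenyl]-4H-chromen-4-one; 13 racemic 1-[4-(benzyloxy)phenyl]prop-2-yn-1-yl methyl carbonate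
Product: 14 racemic 5,7-bis(benzyloxy)-2-[4-(benzyloxy)phenyl]-3-{2,6-bis(benzyloxy)-4-[1-(4-benzyloxyphenyl)prop-2-ynyloxy]phenyl}-4H-chromen-4-one
Conditions: CuCl2·2H2O (5 mol %), DBU (1.5 equiv), MeCN/CH2Cl2, 0 °C, Ar
Reagents that add atoms: none
Why: Copper-catalysed propargylic etherification of a phenol with a propargylic carbonate; loss of carbonate from the copper acetylide gives a copper allenylidene that the phenoxide attacks at the aryl-bearing carbon, so the O-linked 1-arylpropargyl ether should form under basic conditions without acid contact.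

**Step 9**
Reactants: 14 racemic 5,7-bis(benzyloxy)-2-[4-(benzyloxy)phenyl]-3-{2,6-bis(benzyloxy)-4-[1-(4-benzyloxyphenyl)prop-2-ynyloxy]phenyl}-4H-chromen-4-one
Product: 18 racemic 5,7-bis(benzyloxy)-2-[4-(benzyloxy)phenyl]-3-{5,7-bis(benzyloxy)-2-[4-(benzyloxy)phenyl]-2H-chromen-6-yl}-4H-chromen-4-one (hexabenzyl flav-3-ene), via 6-allenylcyclohexa-2,4-dienone 15 (not isolated), via ortho-allenylphenol 16 (not isolated), via ortho-quinone methide 17 (not isolated)
Conditions: PhNEt2 (2 equiv), degassed o-xylene, 140 °C, Ar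
Reagents that add atoms: none
Why: The ether undergoes an aromatic propargyl Claisen rearrangement, a suprafacial [3,3] shift from the ring-D oxygen to an ortho carbon that forms C4–C4a and gives allenyl dienone 15; enolisation to allenylphenol 16 and a 1,5-hydrogen shift from O–H to the central allene carbon then give ortho-quinone methide 17. The closest known reaction type is the thermal rearrangement of aryl propargyl ethers to 2H-chromenes, here in its 1-aryl variant that leads to a flav-3-ene. The single new ring, the pyran ring, closes by a thermal disrotatory oxa-6π electrocyclisation of 17 that re-forms O1–C2. C2 arises without control, as a racemate, because the propargylic C–O bond is broken and rebuilt through planar 17; no element is asked to control it, since step 10 erases this centre and step 11 sets it. The step needs regioselectivity, which ring D secures: its two carbons ortho to the migrating oxygen are equivalent and its other two oxygens are capped as benzyl ethers, so only the para oxygen can become O1 and only the 6-linked flavan can form. It also needs the concerted shift to outrun heterolysis of the electron-rich benzylic propargylic C–O bond, which the fully etherified, acid-free substrate and the non-polar, amine-buffered medium favour.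

**Step 10**
Reactants: 18 racemic hexabenzyl flav-3-ene
Product: 20 5,7-bis(benzyloxy)-2-[4-(benzyloxy)phenyl]-3-{5,7-bis(benzyloxy)-2-[4-(benzyloxy)phenyl]-4H-chromen-6-yl}-4H-chromen-4-one, via potassium chromen-2-ide 19 (not isolated)
Conditions: KOtBu (0.5 equiv), degassed DMSO/THF, rt, Ar; pH 7 buffer quench
Reagents that add atoms: none
Why: Base-mediated 1,3-prototropic isomerisation of a 2H-chromene to the 4H-chromene; tert-butoxide removes the C2–H (benzylic, allylic and alpha to oxygen), and protonation of the delocalised anion at C4 gives the enol ether conjugated with O1 and the 2-aryl ring, which erases the racemic C2 centre.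

**Step 11**
Reactants: 20 5,7-bis(benzyloxy)-2-[4-(benzyloxy)phenyl]-3-{5,7-bis(benzyloxy)-2-[4-(benzyloxy)phenyl]-4H-chromen-6-yl}-4H-chromen-4-one
Product: 21 3-{(2S)-5,7-bis(benzyloxy)-2-[4-(benzyloxy)phenyl]-3,4-dihydro-2H-chromen-6-yl}-5,7-bis(benzyloxy)-2-[4-(benzyloxy)phenyl]-4H-chromen-4-one
Conditions: [Ir(cod)(tBu-PHOX)]BArF (2 mol %, the enantiomer that gives the 2S configuration), H2 (50 bar), CH2Cl2, rt
Reagents that add atoms: none
Why: Iridium-catalysed asymmetric hydrogenation of a 2-aryl-4H-chromene (a cyclic trisubstituted enol ether) with a cationic monovalent iridium phosphine–oxazoline complex; the chiral ligand selects the enantiotopic face of C2=C3, so C2 is set as S under catalyst control, while the tetrasubstituted chromone alkene and the benzyl ethers should not be reduced by this catalyst.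

**Step 12**
Reactants: 21 3-{(2S)-5,7-bis(benzyloxy)-2-[4-(benzyloxy)phenyl]-3,4-dihydro-2H-chromen-6-yl}-5,7-bis(benzyloxy)-2-[4-(benzyloxy)phenyl]-4H-chromen-4-one
Product: 22 3-[(2S)-5,7-dihydroxy-2-(4-hydroxyphenyl)-3,4-dihydro-2H-chromen-6-yl]-5,7-dihydroxy-2-(4-hydroxyphenyl)-4H-chromen-4-one (CNP0304187.1)
Conditions: H2 (1 atm), Pd/C (10 wt %), THF/MeOH, rt
Reagents that add atoms: none
Why: Hydrogenolysis of the six aryl benzyl ethers over zerovalent palladium on carbon; benzyl aryl ethers cleave faster than the cyclic benzylic C2–O1 bond or the tetrasubstituted chromone alkene, so stopping at six equivalents of uptake should leave the S centre and both heterocycles intact.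

**Compound list**

1 | apigenin, 5,7-dihydroxy-2-(4-hydroxyphenyl)-4H-chromen-4-one | O=c1cc(-c2ccc(O)cc2)oc2cc(O)cc(O)c12 | starting material
2 | 5,7-bis(benzyloxy)-2-[4-(benzyloxy)phenyl]-4H-chromen-4-one | O=c1cc(-c2ccc(OCc3ccccc3)cc2)oc2cc(OCc3ccccc3)cc(OCc3ccccc3)c12 | intermediate
3 | 5,7-bis(benzyloxy)-2-[4-(benzyloxy)phenyl]-3-lithio-4H-chromen-4-one | O=c1c([Li])c(-c2ccc(OCc3ccccc3)cc2)oc2cc(OCc3ccccc3)cc(OCc3ccccc3)c12 | intermediate
4 | 5,7-bis(benzyloxy)-2-[4-(benzyloxy)phenyl]-3-iodo-4H-chromen-4-one | O=c1c(I)c(-c2ccc(OCc3ccccc3)cc2)oc2cc(OCc3ccccc3)cc(OCc3ccccc3)c12 | intermediate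
5 | 3,5-bis(benzyloxy)phenol | Oc1cc(OCc2ccccc2)cc(OCc2ccccc2)c1 | starting material
6 | [3,5-bis(benzyloxy)phenoxy]triisopropylsilane | CC(C)[Si](Oc1cc(OCc2ccccc2)cc(OCc2ccccc2)c1)(C(C)C)C(C)C | intermediate
7 | [2,6-bis(benzyloxy)-4-(triisopropylsilyloxy)phenyl]lithium | [Li]c1c(OCc2ccccc2)cc(O[Si](C(C)C)(C(C)C)C(C)C)cc1OCc1ccccc1 | intermediate
8 | 2-[2,6-bis(benzyloxy)-4-(triisopropylsilyloxy)phenyl]-4,4,5,5-tetramethyl-1,3,2-dioxaborolane | CC(C)[Si](Oc1cc(OCc2ccccc2)c(B2OC(C)(C)C(C)(C)O2)c(OCc2ccccc2)c1)(C(C)C)C(C)C | intermediate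
9 | 5,7-bis(benzyloxy)-2-[4-(benzyloxy)phenyl]-3-[2,6-bis(benzyloxy)-4-(triisopropylsilyloxy)phenyl]-4H-chromen-4-one | O=c1c(-c2c(OCc3ccccc3)cc(O[Si](C(C)C)(C(C)C)C(C)C)cc2OCc2ccccc2)c(-c2ccc(OCc3ccccc3)cc2)oc2cc(OCc3ccccc3)cc(OCc3ccccc3)c12 | intermediate
10 | 5,7-bis(benzyloxy)-2-[4-(benzyloxy)phenyl]-3-[2,6-bis(benzyloxy)-4-hydroxyphenyl]-4H-chromen-4-one | O=c1c(-c2c(OCc3ccccc3)cc(O)cc2OCc2ccccc2)c(-c2ccc(OCc3ccccc3)cc2)oc2cc(OCc3ccccc3)cc(OCc3ccccc3)c12 | intermediate
11 | 4-(benzyloxy)benzaldehyde | O=Cc1ccc(OCc2ccccc2)cc1 | starting material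
12 | bromomagnesium 1-[4-(benzyloxy)phenyl]prop-2-yn-1-olate (racemic) | C#CC(O[Mg]Br)c1ccc(OCc2ccccc2)cc1 | intermediate
13 | racemic 1-[4-(benzyloxy)phenyl]prop-2-yn-1-yl methyl carbonate | C#CC(OC(=O)OC)c1ccc(OCc2ccccc2)cc1 | intermediate
14 | racemic 5,7-bis(benzyloxy)-2-[4-(benzyloxy)phenyl]-3-{2,6-bis(benzyloxy)-4-[1-(4-benzyloxyphenyl)prop-2-ynyloxy]phenyl}-4H-chromen-4-one | O=c1c(-c2c(OCc3ccccc3)cc(OC(C#C)c3ccc(OCc4ccccc4)cc3)cc2OCc2ccccc2)c(-c2ccc(OCc3ccccc3)cc2)oc2cc(OCc3ccccc3)cc(OCc3ccccc3)c12 | intermediate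
15 | 3,5-bis(benzyloxy)-6-[3-(4-benzyloxyphenyl)propa-1,2-dienyl]-4-{5,7-bis(benzyloxy)-2-[4-(benzyloxy)phenyl]-4-oxo-4H-chromen-3-yl}cyclohexa-2,4-dien-1-one (stereoisomer mixture) | O=c1c(C2=C(OCc3ccccc3)C(C=C=Cc3ccc(OCc4ccccc4)cc3)C(=O)C=C2OCc2ccccc2)c(-c2ccc(OCc3ccccc3)cc2)oc2cc(OCc3ccccc3)cc(OCc3ccccc3)c12 | intermediate
16 | 5,7-bis(benzyloxy)-2-[4-(benzyloxy)phenyl]-3-{2,6-bis(benzyloxy)-3-[3-(4-benzyloxyphenyl)propa-1,2-dienyl]-4-hydroxyphenyl}-4H-chromen-4-one (racemic allene) | O=c1c(-c2c(OCc3ccccc3)cc(O)c(C=C=Cc3ccc(OCc4ccccc4)cc3)c2OCc2ccccc2)c(-c2ccc(OCc3ccccc3)cc2)oc2cc(OCc3ccccc3)cc(OCc3ccccc3)c12 | intermediate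
17 | 3,5-bis(benzyloxy)-6-[3-(4-benzyloxyphenyl)prop-2-enylidene]-4-{5,7-bis(benzyloxy)-2-[4-(benzyloxy)phenyl]-4-oxo-4H-chromen-3-yl}cyclohexa-2,4-dien-1-one (alkene geometry not specified) | O=c1c(C2=C(OCc3ccccc3)C(=CC=Cc3ccc(OCc4ccccc4)cc3)C(=O)C=C2OCc2ccccc2)c(-c2ccc(OCc3ccccc3)cc2)oc2cc(OCc3ccccc3)cc(OCc3ccccc3)c12 | intermediate
18 | racemic 5,7-bis(benzyloxy)-2-[4-(benzyloxy)phenyl]-3-{5,7-bis(benzyloxy)-2-[4-(benzyloxy)phenyl]-2H-chromen-6-yl}-4H-chromen-4-one | O=c1c(-c2c(OCc3ccccc3)cc3c(c2OCc2ccccc2)C=CC(c2ccc(OCc4ccccc4)cc2)O3)c(-c2ccc(OCc3ccccc3)cc2)oc2cc(OCc3ccccc3)cc(OCc3ccccc3)c12 | intermediate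
19 | potassium salt of the C2 carbanion of 18 (charge delocalised over C2 and C4) | O=c1c(-c2c(OCc3ccccc3)cc3c(c2OCc2ccccc2)C=C[C-](c2ccc(OCc4ccccc4)cc2)O3)c(-c2ccc(OCc3ccccc3)cc2)oc2cc(OCc3ccccc3)cc(OCc3ccccc3)c12.[K+] | intermediate
20 | 5,7-bis(benzyloxy)-2-[4-(benzyloxy)phenyl]-3-{5,7-bis(benzyloxy)-2-[4-(benzyloxy)phenyl]-4H-chromen-6-yl}-4H-chromen-4-one | O=c1c(-c2c(OCc3ccccc3)cc3c(c2OCc2ccccc2)CC=C(c2ccc(OCc4ccccc4)cc2)O3)c(-c2ccc(OCc3ccccc3)cc2)oc2cc(OCc3ccccc3)cc(OCc3ccccc3)c12 | intermediate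
21 | 3-{(2S)-5,7-bis(benzyloxy)-2-[4-(benzyloxy)phenyl]-3,4-dihydro-2H-chromen-6-yl}-5,7-bis(benzyloxy)-2-[4-(benzyloxy)phenyl]-4H-chromen-4-one | O=c1c(-c2c(OCc3ccccc3)cc3c(c2OCc2ccccc2)CC[C@@H](c2ccc(OCc4ccccc4)cc2)O3)c(-c2ccc(OCc3ccccc3)cc2)oc2cc(OCc3ccccc3)cc(OCc3ccccc3)c12 | intermediate
22 | 3-[(2S)-5,7-dihydroxy-2-(4-hydroxyphenyl)-3,4-dihydro-2H-chromen-6-yl]-5,7-dihydroxy-2-(4-hydroxyphenyl)-4H-chromen-4-one | O=c1c(-c2c(O)cc3c(c2O)CC[C@@H](c2ccc(O)cc2)O3)c(-c2ccc(O)cc2)oc2cc(O)cc(O)c12 | target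

**Step count.** Total: 12 steps. Longest linear sequence: 9 steps (steps 1, 2, 5, 6, 8, 9, 10, 11, 12; the branch through steps 3 and 4 is equally long).

**Steps most likely to fail**

1. Step 9 (Claisen cascade). Heterolysis of the benzylic propargylic C–O bond may outrun the sigmatropic shift, so that the ether falls back to the phenol or recombines at carbon. The allenylphenol may also close in a 5-exo sense instead of passing through the hydrogen shift. The fallback sets out from 10 and 11 and returns at 18. Aldehyde 11 would be homologated by a Wittig reaction with (triphenylphosphoranylidene)acetaldehyde in toluene at 80 °C to (E)-3-[4-(benzyloxy)phenyl]prop-2-enal F1. Phenol 10 and F1 would then be condensed with catalytic ethylenediammonium diacetate in toluene at reflux with removal of water. This formal [3+3] annulation of a phenol with an enal attacks the same ortho carbon, loses water to the same quinone methide 17 and closes by the same oxa-6π step. It should therefore give 18 without ever making the ionisable ether.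

2. Step 5 (Suzuki–Miyaura coupling). Transfer of the doubly ortho-substituted aryl group from boron to palladium may be slow, so that protodeboronation of the boronate and reductive loss of iodine consume both partners before the hindered bond forms. The fallback sets out from 6 and 4 and returns at 9. Silyl ether 6 would be lithiated as in step 4 to 7 and transmetalated with ZnCl2 in THF to [2,6-bis(benzyloxy)-4-(triisopropylsilyloxy)phenyl]zinc chloride F2. F2 would be coupled with iodide 4 in a Negishi reaction with Pd2(dba)3 and RuPhos in THF at 60 °C. The organozinc transfers its aryl group to palladium without base or water, which removes the protodeboronation pathway.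

3. Step 10 (isomerisation). Addition of alkoxide or dimsyl anion to the chromone, air oxidation of the C4 anion, incomplete equilibration, or hydrolysis of the enol ether on work-up may erode the material. The fallback sets out from 18 and returns at 20. Hydride abstraction from C2 with Ph3C BF4 in CH2Cl2 at 0 °C would give 5,7-bis(benzyloxy)-2-[4-(benzyloxy)phenyl]-6-{5,7-bis(benzyloxy)-2-[4-(benzyloxy)phenyl]-4-oxo-4H-chromen-3-yl}chromenylium tetrafluoroborate F3. Hydride return from diethyl 2,6-dimethyl-1,4-dihydropyridine-3,5-dicarboxylate (Hantzsch ester) in CH2Cl2, which adds at C4 of 2-arylbenzopyrylium ions, should then give 20 under non-basic conditions, followed by a NaHCO3 wash.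

**Further compounds**

F1 | step 9 | (E)-3-[4-(benzyloxy)phenyl]prop-2-enal | O=C/C=C/c1ccc(OCc2ccccc2)cc1
F2 | step 5 | [2,6-bis(benzyloxy)-4-(triisopropylsilyloxy)phenyl]zinc chloride | Cl[Zn]c1c(OCc2ccccc2)cc(O[Si](C(C)C)(C(C)C)C(C)C)cc1OCc1ccccc1
F3 | step 10 | 5,7-bis(benzyloxy)-2-[4-(benzyloxy)phenyl]-6-{5,7-bis(benzyloxy)-2-[4-(benzyloxy)phenyl]-4-oxo-4H-chromen-3-yl}chromenylium tetrafluoroborate | O=c1c(-c2c(OCc3ccccc3)cc3[o+]c(-c4ccc(OCc5ccccc5)cc4)ccc3c2OCc2ccccc2)c(-c2ccc(OCc3ccccc3)cc2)oc2cc(OCc3ccccc3)cc(OCc3ccccc3)c12.F[B-](F)(F)F
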